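In a one-step world a substrate loses the same number of powers of ten in each equal stretch of time, so I count in decades: with f the fraction of a substrate's own charge still there, its decades lost are minus the logarithm of f. The question is whether to charge the recipe below and stop it at 25 min.

| flask | left-handed substrate | right-handed substrate | partner | protic impurity | precatalyst | added ligand | remark | time |
|---|---|---|---|---|---|---|---|---|
| zeta | 10 mM | 10 mM | 30 mM | 0.50 mM | 1 mM | 0.38 mM | run made earlier |  |
| gamma | 10 mM | 10 mM | 30 mM | 0.50 mM | 1 mM | 0.56 mM | run made earlier |  |
| flask | 10 mM | 10 mM | 30.0 mM | 0.500 mM | 1.0 mM | 0.75 mM |  | 25 min |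

- zeta (time / min: left-handed substrate / %, right-handed substrate / %): 1.50: 34.5, 49.6; 5.00: 14.9, 49.3; 8.00: 7.3, 47.4; 12.0: 0.9, 44.2; 20.0: 0, 43.0; 25.0: 0, 42.9; 30.0: 0, 42.7
- gamma (time / min: left-handed substrate / %, right-handed substrate / %): 2.50: 30.9, 47.7; 4.00: 23.2, 48.5; 6.00: 17.3, 47.2; 8.00: 10.8, 48.8; 12.0: 4.9, 45.8; 20.0: 3.4, 45.3; 30.0: 0, 41.5

(each reading ± 1 percentage point)

- free catalyst is single-handed; left-handed substrate and right-handed substrate are mirror images of each other, charged as a racemate, each of them at the stated concentration
- an excess is the difference of the two amounts in percent of their sum
- an excess is below zero if the other one leads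

* part of the left-handed substrate and right-handed substrate charged together that has reacted at 25 min
* excess of left-handed product over right-handed product in the product at 25 min
* excess of right-handed substrate over left-handed substrate among what is left of the two at 25 min

I take one late reading from each run, with the left-handed substrate still above the scatter. In zeta at 8.00 min the left-handed substrate has lost 0.836 decades and the right-handed 0.0232. In gamma at 12.0 min they have lost 1.01 and 0.0381. Pooled:

s = (0.836 + 1.01) / (0.0232 + 0.0381) = 30.1

I carry s, the decades lost by the left-handed substrate per decade lost by the right-handed, the selectivity factor. It is rough: in these readings the right-handed substrate has lost just 2.6 percentage points and 4.2 points against a scatter of 1 point.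

Up to 8.00 min the left-handed substrate loses 0.104 /min in zeta and 0.0832 /min in gamma, less with more ligand. I assume a straight line in added ligand:

rate at 0.75 mM: 0.0607 /min, so 1.52 decades by 25 min

left-handed f = 3.03%, right-handed f = 89.0%

c = 54.0%, eP = 79.6%, eS = 93.4%

So I charge the recipe and stop at 25 min. The forecast gives 53%, 79% and 89%, “with selectivity around 25–30”; its eS lies below mine.

The flask gives c 53.2%, eP 85.8% and eS 95.1%, so the forecast's c holds while its eP and eS lie low.

free catalyst + left-handed substrate ⇌ catalyst intermediate A (K = 58.0 /M, k = 110 /M/s); free catalyst + right-handed substrate ⇌ catalyst intermediate B (K = 45.0 /M, k = 1500 /M/s); partner + catalyst intermediate A → free catalyst + left-handed product (k = 7.80 /M/s); partner + catalyst intermediate B → free catalyst + right-handed product (k = 0.190 /M/s); precatalyst → free catalyst (k = 0.140 /s); partner + protic impurity → quenched reagent (k = 40.0 /M/s); free catalyst + added ligand ⇌ idle complex, settled at all times (K = 10000 /M) With 2.3% of the left-handed and 91% of the right-handed charge still there, this flask reads s = 41.4, higher than my 30.1. The neighbouring flask with 3.0 mM of added ligand keeps 49% of its left-handed charge at 25.0 min. My s turns that into a right-handed fraction of 97.7% and an eS of 33.2%. That flask holds 98% of its right-handed charge and gives an eS of 33.5%.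

The earlier runs and the new flask come from a simulation for substances that don't exist; the scatter is artificial.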